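**Plan**

- Retrosynthesis: the ten benzyl ethers are removed last. The flavan stereocentres C-2 and C-3 are traced back to the C-2=C-3 enol ether of a flav-2-ene. Ring C of that flavene is cut at C-4–C-3 and at O-1–C-8a, giving the enolate of 3,4-bis(benzyloxy)acetophenone and a benzylic bromide with a bromine on the neighbouring ring carbon.
- Enabling feature: in ring C, O-1/C-2/C-3 is the O–C=C of an aryl ketone enolate (C-2 carries ring B), and C-4/C-4a/C-8a is a benzylic carbon plus its ortho ring carbon. In ring A only C-8a, para to the arm-bearing C-6, carries a halogen, so one [3+3] union closes ring C and can only give the 6-linked flavan.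
- Forward order: ring A of the flavan is built first as a fully substituted benzene from 2-bromo-4,6-difluorobenzoic acid (ester = latent C-4; formyl between the fluorines = future diarylmethine carbon; both fluorines exchanged for benzyloxy). The 1,3-diarylpropan-2-ol arm is grown from the formyl group (olefination, epoxidation, two aryl Grignard openings). The ester becomes CH2Br, ring C is closed, then hydroboration and hydrogenolysis follow.
- Stereochemistry: the carbinol centre of the arm comes from Sharpless asymmetric epoxidation; the diarylmethine centre from SN2 opening of that epoxide at the benzylic carbon with inversion; flavan C-2/C-3 (2,3-trans, 2R,3S) from reagent-controlled syn hydroboration of the flavene with isopinocampheylborane.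

Key step: step 14

Assumption: compounds 1, 9, 14 and 21 are taken as purchasable; each is otherwise one routine step from a commodity arene or phenol.

**Route**

Step 1
Reactants: 1 2-bromo-4,6-difluorobenzoic acid
Product: 2 tert-butyl 2-bromo-4,6-difluorobenzoate
Conditions: tert-butyl 2,2,2-trichloroacetimidate, BF3·OEt2 (cat.), CH2Cl2/cyclohexane, rt
Reagents that add atoms: tert-butyl 2,2,2-trichloroacetimidate, CC(C)(C)OC(=N)C(Cl)(Cl)Cl
Why: Acid-catalysed O-alkylation of the carboxylic acid by the imidate (tert-butyl esterification) needs no attack at the doubly ortho-substituted carbonyl and gives an ester that resists the bases, hydrides and Grignard reagents used up to step 11.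

Step 2
Reactants: 2 tert-butyl 2-bromo-4,6-difluorobenzoate
Product: 4 tert-butyl 6-bromo-2,4-difluoro-3-formylbenzoate, via aryllithium 3 (not isolated)
Conditions: LiN(iPr)2, THF, −78 °C; DMF, −78 to −40 °C; AcOH quench
Reagents that add atoms: N,N-dimethylformamide, CN(C)C=O
Why: Directed ortho-lithiation removes the most acidic ring proton, the one flanked by both fluorines, and formylation of the aryllithium with DMF places the future diarylmethine carbon between the two carbons that will carry oxygen.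

Step 3
Reactants: 4 tert-butyl 6-bromo-2,4-difluoro-3-formylbenzoate
Product: 5 tert-butyl 2,4-bis(benzyloxy)-6-bromo-3-formylbenzoate
Conditions: BnOH (2.2 equiv), Cs2CO3, DMF, rt to 40 °C
Reagents that add atoms: benzyl alcohol, OCc1ccccc1
Why: Nucleophilic aromatic substitution (SNAr) should exchange both fluorines, each ortho to the formyl group and ortho or para to the ester, much faster than the bromine.

Step 4
Reactants: 5 tert-butyl 2,4-bis(benzyloxy)-6-bromo-3-formylbenzoate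
Product: 6 tert-butyl 2,4-bis(benzyloxy)-6-bromo-3-[(E)-3-ethoxy-3-oxoprop-1-en-1-yl]benzoate
Conditions: (EtO)2P(O)CH2CO2Et, NaH, THF, 0 °C to rt
Reagents that add atoms: triethyl phosphonoacetate, CCOC(=O)CP(=O)(OCC)OCC
Why: Horner–Wadsworth–Emmons olefination of an aromatic aldehyde with a stabilised phosphonate anion should give the (E)-cinnamate.

Step 5
Reactants: 6 tert-butyl 2,4-bis(benzyloxy)-6-bromo-3-[(E)-3-ethoxy-3-oxoprop-1-en-1-yl]benzoate
Product: 7 tert-butyl 2,4-bis(benzyloxy)-6-bromo-3-[(E)-3-hydroxyprop-1-en-1-yl]benzoate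
Conditions: iBu2AlH (2.2 equiv), CH2Cl2, −78 °C; aqueous potassium sodium tartrate
Reagents that add atoms: none
Why: 1,2-Reduction of the unhindered conjugated ethyl ester by iBu2AlH should give the (E)-allylic alcohol, while the tert-butyl benzoate, shielded by two ortho substituents, is expected to survive at −78 °C.

Step 6
Reactants: 7 tert-butyl 2,4-bis(benzyloxy)-6-bromo-3-[(E)-3-hydroxyprop-1-en-1-yl]benzoate
Product: 8 tert-butyl 2,4-bis(benzyloxy)-6-bromo-3-[(2S,3S)-3-(hydroxymethyl)oxiran-2-yl]benzoate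
Conditions: Ti(OiPr)4 (10 mol%), L-(+)-diethyl tartrate (12 mol%), t-BuOOH, 4 Å molecular sieves, CH2Cl2, −20 °C
Reagents that add atoms: tert-butyl hydroperoxide, CC(C)(C)OO
Why: Sharpless asymmetric epoxidation of an (E)-allylic alcohol with L-(+)-tartrate should deliver oxygen to the face that gives the (2S,3S)-epoxy alcohol, which fixes the carbinol centre of the arm.

Step 7
Reactants: 8 tert-butyl 2,4-bis(benzyloxy)-6-bromo-3-[(2S,3S)-3-(hydroxymethyl)oxiran-2-yl]benzoate; 9 4-bromo-1,2-bis(benzyloxy)benzene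
Product: 11 tert-butyl 2,4-bis(benzyloxy)-3-[(1R,2R)-1-[3,4-bis(benzyloxy)phenyl]-2,3-dihydroxypropyl]-6-bromobenzoate, via Grignard reagent 10 (not isolated)
Conditions: 9, Mg, THF, rt (gives 10, 3.5 equiv); CuI (20 mol%), then 8, THF, −40 to 0 °C
Reagents that add atoms: none
Why: Copper-catalysed Grignard opening of a 3-aryl-2,3-epoxy alcohol should occur at the benzylic carbon by SN2 with inversion, so the (S)-epoxide carbon becomes the (R)-diarylmethine centre while the neighbouring carbinol centre is untouched.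

Step 8
Reactants: 11 tert-butyl 2,4-bis(benzyloxy)-3-[(1R,2R)-1-[3,4-bis(benzyloxy)phenyl]-2,3-dihydroxypropyl]-6-bromobenzoate
Product: 13 tert-butyl 2,4-bis(benzyloxy)-3-[(R)-[3,4-bis(benzyloxy)phenyl][(2R)-oxiran-2-yl]methyl]-6-bromobenzoate, via primary tosylate 12 (not isolated)
Conditions: TsCl (1.05 equiv), Et3N, Bu2SnO (2 mol%), CH2Cl2, 0 °C; then K2CO3, MeOH, rt
Reagents that add atoms: none
Why: Tin-catalysed selective sulfonylation of the primary hydroxyl followed by intramolecular Williamson displacement by the secondary alkoxide should close the terminal epoxide with retention at the carbinol carbon.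

Step 9
Reactants: 14 1,3,5-tris(benzyloxy)benzene
Product: 15 2-bromo-1,3,5-tris(benzyloxy)benzene
Conditions: N-bromosuccinimide (1.0 equiv), CH2Cl2, −78 to 0 °C
Reagents that add atoms: N-bromosuccinimide, BrN1C(=O)CCC1=O
Why: Electrophilic aromatic bromination of the symmetrical, strongly activated arene can give only one monobromide.

Step 10
Reactants: 13 tert-butyl 2,4-bis(benzyloxy)-3-[(R)-[3,4-bis(benzyloxy)phenyl][(2R)-oxiran-2-yl]methyl]-6-bromobenzoate; 15 2-bromo-1,3,5-tris(benzyloxy)benzene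
Product: 17 tert-butyl 2,4-bis(benzyloxy)-3-[(1R,2S)-1-[3,4-bis(benzyloxy)phenyl]-2-hydroxy-3-[2,4,6-tris(benzyloxy)phenyl]propyl]-6-bromobenzoate, via Grignard reagent 16 (not isolated)
Conditions: 15, Mg, THF, 50 °C (gives 16, 2 equiv); CuI (10 mol%), then 13, THF, −30 to 0 °C
Reagents that add atoms: none
Why: Copper-catalysed Grignard opening of a monosubstituted epoxide should take place at the unsubstituted carbon, which attaches the phloroglucinol ring to the methylene and frees the secondary alcohol without touching either stereocentre.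

Step 11
Reactants: 17 tert-butyl 2,4-bis(benzyloxy)-3-[(1R,2S)-1-[3,4-bis(benzyloxy)phenyl]-2-hydroxy-3-[2,4,6-tris(benzyloxy)phenyl]propyl]-6-bromobenzoate
Product: 18 tert-butyl 2,4-bis(benzyloxy)-3-[(1R,2S)-2-(benzyloxy)-1-[3,4-bis(benzyloxy)phenyl]-3-[2,4,6-tris(benzyloxy)phenyl]propyl]-6-bromobenzoate
Conditions: NaH, BnBr, n-Bu4NI (cat.), THF/DMF, 0 °C to rt
Reagents that add atoms: benzyl bromide, BrCc1ccccc1
Why: Williamson etherification protects the secondary alcohol as a benzyl ether that is removed together with all the others in the last step.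

Step 12
Reactants: 18 tert-butyl 2,4-bis(benzyloxy)-3-[(1R,2S)-2-(benzyloxy)-1-[3,4-bis(benzyloxy)phenyl]-3-[2,4,6-tris(benzyloxy)phenyl]propyl]-6-bromobenzoate
Product: 19 {2,4-bis(benzyloxy)-3-[(1R,2S)-2-(benzyloxy)-1-[3,4-bis(benzyloxy)phenyl]-3-[2,4,6-tris(benzyloxy)phenyl]propyl]-6-bromophenyl}methanol
Conditions: iBu2AlH (4 equiv), CH2Cl2, 0 °C to rt; aqueous potassium sodium tartrate
Reagents that add atoms: none
Why: Exhaustive hydride reduction of the tert-butyl ester with excess iBu2AlH at higher temperature should give the benzylic alcohol, the aryl bromide and benzyl ethers being inert to this reagent.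

Step 13
Reactants: 19 {2,4-bis(benzyloxy)-3-[(1R,2S)-2-(benzyloxy)-1-[3,4-bis(benzyloxy)phenyl]-3-[2,4,6-tris(benzyloxy)phenyl]propyl]-6-bromophenyl}methanol
Product: 20 2,4-bis(benzyloxy)-3-[(1R,2S)-2-(benzyloxy)-1-[3,4-bis(benzyloxy)phenyl]-3-[2,4,6-tris(benzyloxy)phenyl]propyl]-6-bromobenzyl bromide
Conditions: CBr4, PPh3, CH2Cl2, 0 °C; used without purification
Reagents that add atoms: carbon tetrabromide, BrC(Br)(Br)Br
Why: Appel bromination converts the primary benzylic alcohol into the bromide under neutral conditions that spare the acid-labile, electron-rich benzyl system.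

Step 14
Reactants: 20 2,4-bis(benzyloxy)-3-[(1R,2S)-2-(benzyloxy)-1-[3,4-bis(benzyloxy)phenyl]-3-[2,4,6-tris(benzyloxy)phenyl]propyl]-6-bromobenzyl bromide; 21 1-[3,4-bis(benzyloxy)phenyl]ethan-1-one
Product: 23 5,7-bis(benzyloxy)-6-[(1R,2S)-2-(benzyloxy)-1-[3,4-bis(benzyloxy)phenyl]-3-[2,4,6-tris(benzyloxy)phenyl]propyl]-2-[3,4-bis(benzyloxy)phenyl]-4H-chromene, via dihydrochalcone 22 (not isolated)
Conditions: 21 (1.5 equiv), LiN(SiMe3)2, THF, −78 °C, then 20, −78 to 0 °C; then Cs2CO3 (2 equiv), CuI (20 mol%), 1,10-phenanthroline (40 mol%), DMF, 100 °C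
Reagents that add atoms: none
Why: The lithium enolate of 21 is C-benzylated by bromide 20 (SN2 at C-4, forming C-4–C-3) to give ketone 22; Cs2CO3 then regenerates the enolate, whose oxygen is coupled to C-8a by a monovalent-copper/phenanthroline cycle (oxidative addition into C–Br, C–O reductive elimination), forming O-1–C-8a and ring C. The closest known reaction type is the domino C-benzylation/Ullmann-type O-arylation of enolisable ketones with 2-bromobenzyl bromides to 4H-chromenes, together with copper-catalysed intramolecular O-arylation of ketone enolates. Ring C closes as a six-membered ring by attack of the enolate oxygen on the aryl carbon (6-exo with respect to the departing bromide); the competing C-arylation would give a five-membered 2-aroylindane and is not favoured under copper catalysis. No stereocentre is formed: the product is the planar enol ether, C-2 and C-3 are set together in step 15, and the two centres of the side chain are remote from all reacting sites. The selectivities needed are mono-C-alkylation (excess enolate, low temperature, reactive benzylic bromide), O- over C-arylation, and closure on the correct ring carbon, which is secured because C-8a, para to C-6, is the only halogen-bearing carbon of ring A, so only the 6-linked flavan can form.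

Step 15
Reactants: 23 5,7-bis(benzyloxy)-6-[(1R,2S)-2-(benzyloxy)-1-[3,4-bis(benzyloxy)phenyl]-3-[2,4,6-tris(benzyloxy)phenyl]propyl]-2-[3,4-bis(benzyloxy)phenyl]-4H-chromene
Product: 25 (2R,3S)-5,7-bis(benzyloxy)-6-[(1R,2S)-2-(benzyloxy)-1-[3,4-bis(benzyloxy)phenyl]-3-[2,4,6-tris(benzyloxy)phenyl]propyl]-2-[3,4-bis(benzyloxy)phenyl]-3,4-dihydro-2H-chromen-3-ol, via alkylborane 24 (not isolated)
Conditions: isopinocampheylborane (IpcBH2, from (+)-α-pinene), THF, −25 to 0 °C; then NaOH, H2O2, H2O, 0 °C to rt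
Reagents that add atoms: hydrogen peroxide, OO
Why: In this asymmetric hydroboration–oxidation boron should add to C-3 (β to the ring oxygen, away from the aryl-bearing carbon) and hydrogen to C-2 on the same face, so that the 2-aryl and 3-hydroxyl groups end up trans, the chiral borane being chosen to select the face that gives (2R,3S) by analogy with its behaviour towards 1-arylcycloalkenes, and the C–B bond being oxidised with retention.

Step 16
Reactants: 25 (2R,3S)-5,7-bis(benzyloxy)-6-[(1R,2S)-2-(benzyloxy)-1-[3,4-bis(benzyloxy)phenyl]-3-[2,4,6-tris(benzyloxy)phenyl]propyl]-2-[3,4-bis(benzyloxy)phenyl]-3,4-dihydro-2H-chromen-3-ol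
Product: 26 (2R,3S)-2-(3,4-dihydroxyphenyl)-6-[(1R,2S)-1-(3,4-dihydroxyphenyl)-2-hydroxy-3-(2,4,6-trihydroxyphenyl)propyl]-3,4-dihydro-2H-chromene-3,5,7-triol
Conditions: H2 (1 atm), Pd(OH)2/C, THF/MeOH, rt
Reagents that add atoms: none
Why: Catalytic hydrogenolysis should cleave all ten benzyl ethers, aryl and alkyl, in one operation under neutral conditions that leave the four stereocentres and the benzylic C–O bond of ring C unchanged, giving the target.

**Compound list**

1 | 2-bromo-4,6-difluorobenzoic acid | OC(=O)c1c(F)cc(F)cc1Br | starting material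
2 | tert-butyl 2-bromo-4,6-difluorobenzoate | CC(C)(C)OC(=O)c1c(F)cc(F)cc1Br | intermediate
3 | tert-butyl 6-bromo-2,4-difluoro-3-lithiobenzoate | CC(C)(C)OC(=O)c1c(F)c([Li])c(F)cc1Br | intermediate
4 | tert-butyl 6-bromo-2,4-difluoro-3-formylbenzoate | CC(C)(C)OC(=O)c1c(F)c(C=O)c(F)cc1Br | intermediate
5 | tert-butyl 2,4-bis(benzyloxy)-6-bromo-3-formylbenzoate | CC(C)(C)OC(=O)c1c(OCc2ccccc2)c(C=O)c(OCc2ccccc2)cc1Br | intermediate
6 | tert-butyl 2,4-bis(benzyloxy)-6-bromo-3-[(E)-3-ethoxy-3-oxoprop-1-en-1-yl]benzoate | CCOC(=O)/C=C/c1c(OCc2ccccc2)cc(Br)c(C(=O)OC(C)(C)C)c1OCc1ccccc1 | intermediate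
7 | tert-butyl 2,4-bis(benzyloxy)-6-bromo-3-[(E)-3-hydroxyprop-1-en-1-yl]benzoate | OC/C=C/c1c(OCc2ccccc2)cc(Br)c(C(=O)OC(C)(C)C)c1OCc1ccccc1 | intermediate
8 | tert-butyl 2,4-bis(benzyloxy)-6-bromo-3-[(2S,3S)-3-(hydroxymethyl)oxiran-2-yl]benzoate | OC[C@@H]1O[C@H]1c1c(OCc2ccccc2)cc(Br)c(C(=O)OC(C)(C)C)c1OCc1ccccc1 | intermediate
9 | 4-bromo-1,2-bis(benzyloxy)benzene | Brc1ccc(OCc2ccccc2)c(OCc2ccccc2)c1 | starting material
10 | [3,4-bis(benzyloxy)phenyl]magnesium bromide | Br[Mg]c1ccc(OCc2ccccc2)c(OCc2ccccc2)c1 | intermediate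
11 | tert-butyl 2,4-bis(benzyloxy)-3-[(1R,2R)-1-[3,4-bis(benzyloxy)phenyl]-2,3-dihydroxypropyl]-6-bromobenzoate | OC[C@H](O)[C@H](c1ccc(OCc2ccccc2)c(OCc2ccccc2)c1)c1c(OCc2ccccc2)cc(Br)c(C(=O)OC(C)(C)C)c1OCc1ccccc1 | intermediate
12 | tert-butyl 2,4-bis(benzyloxy)-3-[(1R,2R)-1-[3,4-bis(benzyloxy)phenyl]-2-hydroxy-3-(tosyloxy)propyl]-6-bromobenzoate | Cc1ccc(cc1)S(=O)(=O)OC[C@H](O)[C@H](c1ccc(OCc2ccccc2)c(OCc2ccccc2)c1)c1c(OCc2ccccc2)cc(Br)c(C(=O)OC(C)(C)C)c1OCc1ccccc1 | intermediate
13 | tert-butyl 2,4-bis(benzyloxy)-3-[(R)-[3,4-bis(benzyloxy)phenyl][(2R)-oxiran-2-yl]methyl]-6-bromobenzoate | C1O[C@@H]1[C@H](c1ccc(OCc2ccccc2)c(OCc2ccccc2)c1)c1c(OCc2ccccc2)cc(Br)c(C(=O)OC(C)(C)C)c1OCc1ccccc1 | intermediate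
14 | 1,3,5-tris(benzyloxy)benzene | c1c(OCc2ccccc2)cc(OCc2ccccc2)cc1OCc1ccccc1 | starting material
15 | 2-bromo-1,3,5-tris(benzyloxy)benzene | Brc1c(OCc2ccccc2)cc(OCc2ccccc2)cc1OCc1ccccc1 | intermediate
16 | [2,4,6-tris(benzyloxy)phenyl]magnesium bromide | Br[Mg]c1c(OCc2ccccc2)cc(OCc2ccccc2)cc1OCc1ccccc1 | intermediate
17 | tert-butyl 2,4-bis(benzyloxy)-3-[(1R,2S)-1-[3,4-bis(benzyloxy)phenyl]-2-hydroxy-3-[2,4,6-tris(benzyloxy)phenyl]propyl]-6-bromobenzoate | C(c1c(OCc2ccccc2)cc(OCc2ccccc2)cc1OCc1ccccc1)[C@H](O)[C@H](c1ccc(OCc2ccccc2)c(OCc2ccccc2)c1)c1c(OCc2ccccc2)cc(Br)c(C(=O)OC(C)(C)C)c1OCc1ccccc1 | intermediate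
18 | tert-butyl 2,4-bis(benzyloxy)-3-[(1R,2S)-2-(benzyloxy)-1-[3,4-bis(benzyloxy)phenyl]-3-[2,4,6-tris(benzyloxy)phenyl]propyl]-6-bromobenzoate | C(c1c(OCc2ccccc2)cc(OCc2ccccc2)cc1OCc1ccccc1)[C@H](OCc1ccccc1)[C@H](c1ccc(OCc2ccccc2)c(OCc2ccccc2)c1)c1c(OCc2ccccc2)cc(Br)c(C(=O)OC(C)(C)C)c1OCc1ccccc1 | intermediate
19 | {2,4-bis(benzyloxy)-3-[(1R,2S)-2-(benzyloxy)-1-[3,4-bis(benzyloxy)phenyl]-3-[2,4,6-tris(benzyloxy)phenyl]propyl]-6-bromophenyl}methanol | C(c1c(OCc2ccccc2)cc(OCc2ccccc2)cc1OCc1ccccc1)[C@H](OCc1ccccc1)[C@H](c1ccc(OCc2ccccc2)c(OCc2ccccc2)c1)c1c(OCc2ccccc2)cc(Br)c(CO)c1OCc1ccccc1 | intermediate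
20 | 2,4-bis(benzyloxy)-3-[(1R,2S)-2-(benzyloxy)-1-[3,4-bis(benzyloxy)phenyl]-3-[2,4,6-tris(benzyloxy)phenyl]propyl]-6-bromobenzyl bromide | C(c1c(OCc2ccccc2)cc(OCc2ccccc2)cc1OCc1ccccc1)[C@H](OCc1ccccc1)[C@H](c1ccc(OCc2ccccc2)c(OCc2ccccc2)c1)c1c(OCc2ccccc2)cc(Br)c(CBr)c1OCc1ccccc1 | intermediate
21 | 1-[3,4-bis(benzyloxy)phenyl]ethan-1-one | CC(=O)c1ccc(OCc2ccccc2)c(OCc2ccccc2)c1 | starting material
22 | 3-{2,4-bis(benzyloxy)-3-[(1R,2S)-2-(benzyloxy)-1-[3,4-bis(benzyloxy)phenyl]-3-[2,4,6-tris(benzyloxy)phenyl]propyl]-6-bromophenyl}-1-[3,4-bis(benzyloxy)phenyl]propan-1-one | C(c1c(OCc2ccccc2)cc(OCc2ccccc2)cc1OCc1ccccc1)[C@H](OCc1ccccc1)[C@H](c1ccc(OCc2ccccc2)c(OCc2ccccc2)c1)c1c(OCc2ccccc2)cc(Br)c(CCC(=O)c2ccc(OCc3ccccc3)c(OCc3ccccc3)c2)c1OCc1ccccc1 | intermediate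
23 | 5,7-bis(benzyloxy)-6-[(1R,2S)-2-(benzyloxy)-1-[3,4-bis(benzyloxy)phenyl]-3-[2,4,6-tris(benzyloxy)phenyl]propyl]-2-[3,4-bis(benzyloxy)phenyl]-4H-chromene | C(c1c(OCc2ccccc2)cc(OCc2ccccc2)cc1OCc1ccccc1)[C@H](OCc1ccccc1)[C@H](c1ccc(OCc2ccccc2)c(OCc2ccccc2)c1)c1c(OCc2ccccc2)cc2c(c1OCc1ccccc1)CC=C(c1ccc(OCc3ccccc3)c(OCc3ccccc3)c1)O2 | intermediate
24 | C-3 (isopinocampheyl)borane adduct of 23 (boron on C-3 trans to the 2-aryl group; same spatial arrangement at C-2 and C-3 as in 25) | C(c1c(OCc2ccccc2)cc(OCc2ccccc2)cc1OCc1ccccc1)[C@H](OCc1ccccc1)[C@H](c1ccc(OCc2ccccc2)c(OCc2ccccc2)c1)c1c(OCc2ccccc2)cc2c(c1OCc1ccccc1)C[C@H]([BH][C@@H]1C[C@@H]3C[C@H]([C@H]1C)C3(C)C)[C@@H](c1ccc(OCc3ccccc3)c(OCc3ccccc3)c1)O2 | intermediate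
25 | (2R,3S)-5,7-bis(benzyloxy)-6-[(1R,2S)-2-(benzyloxy)-1-[3,4-bis(benzyloxy)phenyl]-3-[2,4,6-tris(benzyloxy)phenyl]propyl]-2-[3,4-bis(benzyloxy)phenyl]-3,4-dihydro-2H-chromen-3-ol | C(c1c(OCc2ccccc2)cc(OCc2ccccc2)cc1OCc1ccccc1)[C@H](OCc1ccccc1)[C@H](c1ccc(OCc2ccccc2)c(OCc2ccccc2)c1)c1c(OCc2ccccc2)cc2c(c1OCc1ccccc1)C[C@H](O)[C@@H](c1ccc(OCc3ccccc3)c(OCc3ccccc3)c1)O2 | intermediate
26 | (2R,3S)-2-(3,4-dihydroxyphenyl)-6-[(1R,2S)-1-(3,4-dihydroxyphenyl)-2-hydroxy-3-(2,4,6-trihydroxyphenyl)propyl]-3,4-dihydro-2H-chromene-3,5,7-triol | Oc1cc(O)c(C[C@H](O)[C@H](c2ccc(O)c(O)c2)c2c(O)cc3c(c2O)C[C@H](O)[C@@H](c2ccc(O)c(O)c2)O3)c(O)c1 | target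

**Step count and risks**

Total steps: 16. Longest linear sequence: 15 steps (steps 1–8 and 10–16, from 1 to 26); step 9 is a one-step side branch.

Steps most likely to fail:

Step 14. The enolate may be alkylated twice, or the electron-rich benzylic bromide may ionise and self-condense before the C–C bond forms. Fallback: setting out from alcohol 19, oxidation with MnO2 should give 2,4-bis(benzyloxy)-3-[(1R,2S)-2-(benzyloxy)-1-[3,4-bis(benzyloxy)phenyl]-3-[2,4,6-tris(benzyloxy)phenyl]propyl]-6-bromobenzaldehyde F1. Claisen–Schmidt condensation of F1 with 21 (KOH, EtOH/THF) should give the (E)-chalcone F2, and conjugate reduction with [CuH(PPh3)]6 should give ketone 22, where the route is rejoined; 22 is then closed to 23 with the copper conditions of step 14. This replaces enolate alkylation by aldol condensation and 1,4-reduction.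

Step 7. The epoxide opening may lose regio- or stereochemical fidelity, through attack at the non-benzylic carbon or ionisation of the electron-rich benzylic epoxide before the aryl group is delivered. Fallback: setting out from 8, a Friedel–Crafts opening with excess 1,2-bis(benzyloxy)benzene in hexafluoroisopropanol (or with catalytic BF3·OEt2 at −78 °C) uses the arene as a π-nucleophile that should attack the acid-activated benzylic carbon para to a benzyloxy group and anti to the breaking C–O bond. It comes back to the route at 11; this fallback makes no new compound (F0).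

Step 15. The chiral borane may discriminate poorly between the two faces of the nearly planar chromene, or the β-alkoxyborane may undergo ring-opening elimination. Fallback: setting out from 23, hydroboration with BH3·SMe2 followed by NaOH/H2O2 should give both 2,3-trans products, 25 and the (2S,3R)-diastereomer F3. These are diastereomers because of the fixed side-chain centres and can be separated by chromatography, coming back to the route at 25. This replaces reagent control by separation.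

Further compounds
F1 | step 14 | 2,4-bis(benzyloxy)-3-[(1R,2S)-2-(benzyloxy)-1-[3,4-bis(benzyloxy)phenyl]-3-[2,4,6-tris(benzyloxy)phenyl]propyl]-6-bromobenzaldehyde | C(c1c(OCc2ccccc2)cc(OCc2ccccc2)cc1OCc1ccccc1)[C@H](OCc1ccccc1)[C@H](c1ccc(OCc2ccccc2)c(OCc2ccccc2)c1)c1c(OCc2ccccc2)cc(Br)c(C=O)c1OCc1ccccc1
F2 | step 14 | (E)-3-{2,4-bis(benzyloxy)-3-[(1R,2S)-2-(benzyloxy)-1-[3,4-bis(benzyloxy)phenyl]-3-[2,4,6-tris(benzyloxy)phenyl]propyl]-6-bromophenyl}-1-[3,4-bis(benzyloxy)phenyl]prop-2-en-1-one | C(c1c(OCc2ccccc2)cc(OCc2ccccc2)cc1OCc1ccccc1)[C@H](OCc1ccccc1)[C@H](c1ccc(OCc2ccccc2)c(OCc2ccccc2)c1)c1c(OCc2ccccc2)cc(Br)c(/C=C/C(=O)c2ccc(OCc3ccccc3)c(OCc3ccccc3)c2)c1OCc1ccccc1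
F0 | step 7 | none | none
F3 | step 15 | (2S,3R)-5,7-bis(benzyloxy)-6-[(1R,2S)-2-(benzyloxy)-1-[3,4-bis(benzyloxy)phenyl]-3-[2,4,6-tris(benzyloxy)phenyl]propyl]-2-[3,4-bis(benzyloxy)phenyl]-3,4-dihydro-2H-chromen-3-ol | C(c1c(OCc2ccccc2)cc(OCc2ccccc2)cc1OCc1ccccc1)[C@H](OCc1ccccc1)[C@H](c1ccc(OCc2ccccc2)c(OCc2ccccc2)c1)c1c(OCc2ccccc2)cc2c(c1OCc1ccccc1)C[C@@H](O)[C@H](c1ccc(OCc3ccccc3)c(OCc3ccccc3)c1)O2
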